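Locants: dioxolane ring O1–O2–C3–C4–C5, acetic acid arm on C3, side chain C1′–C15′ on C5.
Cuts: the arm CO2H goes back to CH2CH2OSi. The chain is cut at C9′=C10′ (Julia–Kocienski), C7′=C8′ (stabilised Wittig) and C4′–C5′ (Wittig, then diimide), which leaves a C4′ ester. O1–C5 and C1′–C2′ are then cut together, and last C3–O2 (oxetane plus H2O2).
Enabling feature: the C5 methyl group, C5 and C1′ form the CH3–C(=CH2) end of a methallyl group attached to C3 through C4. The C3 oxygen can be a tertiary OOH with no α-hydrogen, and C1′–C2′ is a plain CH2–CH2 bond that a C1′ radical and an acrylate can form.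
Forward: the C8 skeleton comes from stannylcupration and Stille coupling, then epoxide, 1,3-diol, oxetane and hydroperoxide. The only ring closes in the key step, which also starts the chain. The chain then grows outward (C4′, C7′, C9′, C15′) and the arm is oxidised last.
Stereochemistry: C3 comes from Sharpless epoxidation with L-(+)-tartrate, is carried through the tertiary alcohol and is inverted once in the oxetane opening. C5 comes from the 1,3-trans preference of the reversible peroxymercuration. 7′E comes from the stabilised ylide, 9′E from the Julia–Kocienski step, and 12′Z is bought with (3Z)-hex-3-en-1-ol.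

Key step: step 10

Remark on the chemistry: anhydrous ethereal H2O2 is assumed to be made from the commercial aqueous reagent by extraction and drying. The alkene from the first Wittig reaction is drawn as the expected Z isomer, and its geometry is erased by the diimide step.

Step 1
Reactants: 1 ethyl but-2-ynoate
Product: 2 ethyl (2E)-3-(tributylstannyl)but-2-enoate
Conditions: Bu3SnH, LiN(iPr)2, THF, 0 °C; CuBr·SMe2, −78 °C; then 1, MeOH, −78 °C
Reagents that add atoms: tributyltin hydride, CCCC[SnH](CCCC)CCCC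
Why: Syn stannylcupration of an ynoate places tin on the β-carbon, and protonation of the alkenylcopper by MeOH at −78 °C, before it can isomerise, fixes the E geometry with tin trans to the ester.

Step 2
Reactants: 2 ethyl (2E)-3-(tributylstannyl)but-2-enoate, 3 3-chloro-2-methylprop-1-ene
Product: 4 ethyl (2E)-3,5-dimethylhexa-2,5-dienoate
Conditions: Pd2(dba)3 (2.5 mol %), P(2-furyl)3 (10 mol %), NMP, 45 °C
Reagents that add atoms: none
Why: In this Stille coupling the allylic chloride adds oxidatively to zerovalent palladium to give a symmetrical methallyl complex (no regiochemical issue), and the alkenylstannane transfers with retention, so the skipped dienoate keeps the E geometry under neutral conditions.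

Step 3
Reactants: 4 ethyl (2E)-3,5-dimethylhexa-2,5-dienoate
Product: 5 (2E)-3,5-dimethylhexa-2,5-dien-1-ol
Conditions: iBu2AlH (2.2 equiv), CH2Cl2, −78 °C; aq potassium sodium tartrate
Reagents that add atoms: none
Why: 1,2-Reduction of an enoate with iBu2AlH gives the allylic alcohol without touching either alkene or moving the skipped diene into conjugation.

Step 4
Reactants: 5 (2E)-3,5-dimethylhexa-2,5-dien-1-ol
Product: 6 [(2S,3S)-3-methyl-3-(2-methylprop-2-en-1-yl)oxiran-2-yl]methanol
Conditions: Ti(OiPr)4 (10 mol %), L-(+)-diisopropyl tartrate (12 mol %), tBuOOH, 4 Å molecular sieves, CH2Cl2, −20 °C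
Reagents that add atoms: tert-butyl hydroperoxide, CC(C)(C)OO
Why: Sharpless asymmetric epoxidation oxidises only the alkene of the titanium-bound allylic alcohol, and for this geraniol-type E substrate the L-(+)-tartrate ligand directs oxygen to the face that gives the (2S,3S) epoxide.

Step 5
Reactants: 6 [(2S,3S)-3-methyl-3-(2-methylprop-2-en-1-yl)oxiran-2-yl]methanol
Product: 7 (3S)-3,5-dimethylhex-5-ene-1,3-diol
Conditions: NaAlH2(OCH2CH2OMe)2, THF, 0 °C to rt
Reagents that add atoms: none
Why: In this directed reductive opening of a 2,3-epoxy alcohol the aluminium alkoxide delivers hydride internally to C2, so the 1,3-diol forms with the C3–O bond and its configuration untouched.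

Step 6
Reactants: 7 (3S)-3,5-dimethylhex-5-ene-1,3-diol
Product: 9 (2S)-2-methyl-2-(2-methylprop-2-en-1-yl)oxetane, via primary tosylate 8 (not isolated)
Conditions: n-BuLi (1.0 equiv), THF, 0 °C; TsCl (1.0 equiv); n-BuLi (1.1 equiv), 0 to 45 °C
Reagents that add atoms: 4-methylbenzenesulfonyl chloride, Cc1ccc(cc1)S(=O)(=O)Cl (its atoms stay in 8 only and leave on ring closure)
Why: Selective sulfonylation of the unhindered primary oxygen followed by 4-exo-tet Williamson closure by the tertiary alkoxide is the standard one-flask oxetane synthesis from 1,3-diols and leaves the tertiary C–O bond, and so the configuration, intact.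

Step 7
Reactants: 9 (2S)-2-methyl-2-(2-methylprop-2-en-1-yl)oxetane, 10 hydrogen peroxide
Product: 11 (3R)-3-hydroperoxy-3,5-dimethylhex-5-en-1-ol
Conditions: H2O2 (anhydrous, Et2O, excess), Me3SiOTf (10 mol %), −78 to 0 °C
Reagents that add atoms: none
Why: In this Lewis-acid-promoted perhydrolysis of a 2,2-dialkyl oxetane the activated ring oxygen is displaced at the tertiary carbon from the rear by H2O2, so (S)-9 should give (R)-11 with inversion, while the ether medium and low temperature keep the acidity below what is needed to protonate the methallyl alkene.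

Step 8
Reactants: 11 (3R)-3-hydroperoxy-3,5-dimethylhex-5-en-1-ol
Product: 13 tert-butyl({(3R)-3-[(2-methoxypropan-2-yl)peroxy]-3,5-dimethylhex-5-en-1-yl}oxy)diphenylsilane, via peroxyketal alcohol 12 (not isolated)
Conditions: 2-methoxypropene (1.2 equiv), PPTS (5 mol %), CH2Cl2, 0 °C; then imidazole, tBuPh2SiCl, rt
Reagents that add atoms: 2-methoxypropene, C=C(C)OC; tert-butyl(chloro)diphenylsilane, CC(C)(C)[Si](Cl)(c1ccccc1)c1ccccc1
Why: Acid-catalysed peroxyketal formation takes the more acidic, α-effect OOH group ahead of the alcohol, and once imidazole has quenched the PPTS the remaining primary OH is silylated under standard chlorosilane/imidazole conditions, which avoids any contest between OOH and OH for the silyl chloride.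

Step 9
Reactants: 13 tert-butyl({(3R)-3-[(2-methoxypropan-2-yl)peroxy]-3,5-dimethylhex-5-en-1-yl}oxy)diphenylsilane
Product: 14 tert-butyl{[(3R)-3-hydroperoxy-3,5-dimethylhex-5-en-1-yl]oxy}diphenylsilane
Conditions: AcOH/THF/H2O, rt
Reagents that add atoms: none
Why: Mild acid hydrolysis of a 2-methoxyprop-2-yl peroxyketal frees the hydroperoxide, and the tert-butyldiphenylsilyl ether and the 1,1-disubstituted alkene are inert to aqueous acetic acid.

Step 10
Reactants: 14 tert-butyl{[(3R)-3-hydroperoxy-3,5-dimethylhex-5-en-1-yl]oxy}diphenylsilane, 15 methyl acrylate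
Product: 17 methyl 4-[(3S,5S)-5-(2-{[tert-butyl(diphenyl)silyl]oxy}ethyl)-3,5-dimethyl-1,2-dioxolan-3-yl]butanoate, via mercuriomethyl dioxolane 16 (not isolated)
Conditions: Hg(OAc)2 (1.05 equiv), HClO4 (5 mol %), CH2Cl2, rt; then 15 (20 equiv), NaBH(OMe)3 (slow addition), CH2Cl2, −20 to 0 °C
Reagents that add atoms: mercury diacetate, CC(=O)O[Hg]OC(C)=O (its atoms stay in 16 only)
Why: Proposed new method: Hg(OAc)2 converts the terminal alkene into a mercurinium ion whose substituted carbon C5 is captured by the terminal oxygen of the tertiary C3 hydroperoxide in a Markovnikov 5-exo-trig closure (O1–C5), which is the known cycloperoxymercuration of homoallylic hydroperoxides and gives the mercuriomethyl-1,2-dioxolane 16. NaBH(OMe)3 then exchanges acetate for hydride, the alkylmercury hydride sheds mercury, and the primary C1′ radical adds to the β-carbon of methyl acrylate (C1′–C2′) before the ester-stabilised radical takes hydrogen from further mercury hydride, which is the Giese reductive alkylation of solvomercuration adducts, its use on a β-peroxyalkylmercurial being the untested part. The selectivity needed is addition ahead of attack of the radical on the adjacent O–O bond (oxirane plus alkoxyl radical) and ahead of direct hydrogen transfer: a nucleophilic primary radical should add to acrylate held at multimolar concentration faster than the unimolecular oxirane closure known for β-peroxyalkyl radicals, low temperature favours the bimolecular path, and slow hydride addition keeps the mercury hydride scarce. C3 is not touched, and the new C5 centre is governed by the C3 substituents, the CH2HgOAc group settling trans to the bulky silyloxyethyl arm, while the HClO4-catalysed reversibility of peroxymercuration lets the mixture move toward this less crowded isomer before hydride is added. Because the radical centre is exocyclic, C5 keeps its configuration through the alkylation, and the minor cis isomer should be removable by chromatography of 17. The substrate suits the step because neither peroxide carbon bears hydrogen, the alcohol is masked so that only OOH can capture the mercurinium ion, and no second alkene is present.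

Step 11
Reactants: 17 methyl 4-[(3S,5S)-5-(2-{[tert-butyl(diphenyl)silyl]oxy}ethyl)-3,5-dimethyl-1,2-dioxolan-3-yl]butanoate
Product: 18 4-[(3S,5S)-5-(2-{[tert-butyl(diphenyl)silyl]oxy}ethyl)-3,5-dimethyl-1,2-dioxolan-3-yl]butanal
Conditions: iBu2AlH (1.1 equiv), CH2Cl2, −78 °C; MeOH, aq potassium sodium tartrate
Reagents that add atoms: none
Why: Partial reduction of a methyl ester with one equivalent of iBu2AlH stops at the aluminium hemiacetal at −78 °C, a temperature at which hindered dialkyl peroxides are not attacked.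

Step 12
Reactants: 18 4-[(3S,5S)-5-(2-{[tert-butyl(diphenyl)silyl]oxy}ethyl)-3,5-dimethyl-1,2-dioxolan-3-yl]butanal, 19 [2-(1,3-dioxolan-2-yl)ethyl]triphenylphosphonium bromide
Product: 20 tert-butyl(2-{(3S,5S)-5-[(4Z)-6-(1,3-dioxolan-2-yl)hex-4-en-1-yl]-3,5-dimethyl-1,2-dioxolan-3-yl}ethoxy)diphenylsilane
Conditions: 19, NaN(SiMe3)2, THF, 0 °C; then 18, −78 °C to rt
Reagents that add atoms: none
Why: Wittig olefination with a non-stabilised ylide adds C5′–C7′ with C7′ masked as an acetal, and the fully substituted peroxide carbons rule out base-induced Kornblum–DeLaMare fragmentation.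

Step 13
Reactants: 20 tert-butyl(2-{(3S,5S)-5-[(4Z)-6-(1,3-dioxolan-2-yl)hex-4-en-1-yl]-3,5-dimethyl-1,2-dioxolan-3-yl}ethoxy)diphenylsilane
Product: 21 tert-butyl(2-{(3S,5S)-5-[6-(1,3-dioxolan-2-yl)hexyl]-3,5-dimethyl-1,2-dioxolan-3-yl}ethoxy)diphenylsilane
Conditions: KO2CN=NCO2K, AcOH, CH2Cl2/MeOH, 0 °C to rt
Reagents that add atoms: none
Why: Diimide reduction transfers two hydrogens to the C=C bond in a concerted way and leaves the O–O bond alone, which is why it is the standard method for saturating alkenes in cyclic peroxides where catalytic hydrogenation would cleave them.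

Step 14
Reactants: 21 tert-butyl(2-{(3S,5S)-5-[6-(1,3-dioxolan-2-yl)hexyl]-3,5-dimethyl-1,2-dioxolan-3-yl}ethoxy)diphenylsilane
Product: 22 7-[(3S,5S)-5-(2-{[tert-butyl(diphenyl)silyl]oxy}ethyl)-3,5-dimethyl-1,2-dioxolan-3-yl]heptanal
Conditions: 1 M HCl, THF, rt
Reagents that add atoms: water, O
Why: Acid-catalysed acetal hydrolysis frees the C7′ aldehyde under conditions that the acid-stable tert-butyldiphenylsilyl ether and the tetrasubstituted peroxide tolerate.

Step 15
Reactants: 22 7-[(3S,5S)-5-(2-{[tert-butyl(diphenyl)silyl]oxy}ethyl)-3,5-dimethyl-1,2-dioxolan-3-yl]heptanal, 23 (triphenylphosphoranylidene)acetaldehyde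
Product: 24 (2E)-9-[(3S,5S)-5-(2-{[tert-butyl(diphenyl)silyl]oxy}ethyl)-3,5-dimethyl-1,2-dioxolan-3-yl]non-2-enal
Conditions: toluene, 70 °C
Reagents that add atoms: none
Why: Wittig olefination with a stabilised formyl ylide is E-selective and base-free, sets C7′=C8′ and stops at the enal because the conjugated product is less electrophilic than the saturated aldehyde.

Step 16
Reactants: 25 (3Z)-hex-3-en-1-ol
Product: 26 5-{[(3Z)-hex-3-en-1-yl]sulfanyl}-1-phenyl-1H-tetrazole
Conditions: 1-phenyl-1H-tetrazole-5-thiol, PPh3, DIAD, THF, 0 °C to rt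
Reagents that add atoms: 1-phenyl-1H-tetrazole-5-thiol, Sc1nnnn1-c1ccccc1
Why: Mitsunobu thioetherification of a primary alcohol with the acidic tetrazole thiol is routine and does not disturb the Z alkene.

Step 17
Reactants: 26 5-{[(3Z)-hex-3-en-1-yl]sulfanyl}-1-phenyl-1H-tetrazole, 10 hydrogen peroxide
Product: 27 5-{[(3Z)-hex-3-en-1-yl]sulfonyl}-1-phenyl-1H-tetrazole
Conditions: (NH4)6Mo7O24·4H2O (10 mol %), 30 % aq H2O2, EtOH, 0 °C to rt
Reagents that add atoms: none
Why: Molybdate-catalysed oxidation of a sulfide to the sulfone is much faster than epoxidation of an isolated disubstituted alkene, so the Z alkene survives.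

Step 18
Reactants: 24 (2E)-9-[(3S,5S)-5-(2-{[tert-butyl(diphenyl)silyl]oxy}ethyl)-3,5-dimethyl-1,2-dioxolan-3-yl]non-2-enal, 27 5-{[(3Z)-hex-3-en-1-yl]sulfonyl}-1-phenyl-1H-tetrazole
Product: 28 tert-butyl(2-{(3S,5S)-3,5-dimethyl-5-[(7E,9E,12Z)-pentadeca-7,9,12-trien-1-yl]-1,2-dioxolan-3-yl}ethoxy)diphenylsilane
Conditions: 27, KN(SiMe3)2, THF, −78 °C; then 24, −78 °C to rt
Reagents that add atoms: none
Why: Julia–Kocienski olefination of an alkyl phenyltetrazolyl sulfone with an α,β-unsaturated aldehyde is the polarity that reliably favours the E alkene, so C9′=C10′ forms E next to the preset 7′E and 12′Z bonds, and the peroxide has no α-hydrogen for the base to remove.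

Step 19
Reactants: 28 tert-butyl(2-{(3S,5S)-3,5-dimethyl-5-[(7E,9E,12Z)-pentadeca-7,9,12-trien-1-yl]-1,2-dioxolan-3-yl}ethoxy)diphenylsilane
Product: 29 2-{(3S,5S)-3,5-dimethyl-5-[(7E,9E,12Z)-pentadeca-7,9,12-trien-1-yl]-1,2-dioxolan-3-yl}ethan-1-ol
Conditions: Bu4NF, AcOH, THF, 0 °C to rt
Reagents that add atoms: none
Why: Fluoride-induced desilylation, buffered with acetic acid, removes the silyl ether without a basic medium that could shift the skipped alkene.

Step 20
Reactants: 29 2-{(3S,5S)-3,5-dimethyl-5-[(7E,9E,12Z)-pentadeca-7,9,12-trien-1-yl]-1,2-dioxolan-3-yl}ethan-1-ol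
Product: 31 {(3R,5S)-3,5-dimethyl-5-[(7E,9E,12Z)-pentadeca-7,9,12-trien-1-yl]-1,2-dioxolan-3-yl}acetic acid, via dioxolanylacetaldehyde 30 (not isolated)
Conditions: TEMPO (20 mol %), PhI(OAc)2 (2.5 equiv), MeCN/pH 7 phosphate buffer, 0 °C to rt
Reagents that add atoms: water, O
Why: Oxoammonium-catalysed oxidation (TEMPO/PhI(OAc)2 in aqueous acetonitrile) takes a primary alcohol through the aldehyde hydrate to the acid near neutrality, sparing the triene and the O–O bond and giving the β-peroxy aldehyde no time to eliminate, and the change of descriptor at C3 from S to R reflects substituent priorities only.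

Compound list
1 | ethyl but-2-ynoate | CCOC(=O)C#CC | starting material
2 | ethyl (2E)-3-(tributylstannyl)but-2-enoate | CCOC(=O)/C=C(\C)[Sn](CCCC)(CCCC)CCCC | intermediate
3 | 3-chloro-2-methylprop-1-ene | C=C(C)CCl | starting material
4 | ethyl (2E)-3,5-dimethylhexa-2,5-dienoate | C=C(C)C/C(C)=C/C(=O)OCC | intermediate
5 | (2E)-3,5-dimethylhexa-2,5-dien-1-ol | C=C(C)C/C(C)=C/CO | intermediate
6 | [(2S,3S)-3-methyl-3-(2-methylprop-2-en-1-yl)oxiran-2-yl]methanol | C=C(C)C[C@]1(C)O[C@H]1CO | intermediate
7 | (3S)-3,5-dimethylhex-5-ene-1,3-diol | C=C(C)C[C@@](C)(CCO)O | intermediate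
8 | (3S)-3-hydroxy-3,5-dimethylhex-5-en-1-yl 4-methylbenzenesulfonate | C=C(C)C[C@@](C)(CCOS(=O)(=O)c1ccc(C)cc1)O | intermediate
9 | (2S)-2-methyl-2-(2-methylprop-2-en-1-yl)oxetane | C=C(C)C[C@@]1(C)CCO1 | intermediate
10 | hydrogen peroxide | OO | starting material
11 | (3R)-3-hydroperoxy-3,5-dimethylhex-5-en-1-ol | C=C(C)C[C@](C)(CCO)OO | intermediate
12 | (3R)-3-[(2-methoxypropan-2-yl)peroxy]-3,5-dimethylhex-5-en-1-ol | C=C(C)C[C@](C)(CCO)OOC(C)(C)OC | intermediate
13 | tert-butyl({(3R)-3-[(2-methoxypropan-2-yl)peroxy]-3,5-dimethylhex-5-en-1-yl}oxy)diphenylsilane | C=C(C)C[C@](C)(CCO[Si](c1ccccc1)(c1ccccc1)C(C)(C)C)OOC(C)(C)OC | intermediate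
14 | tert-butyl{[(3R)-3-hydroperoxy-3,5-dimethylhex-5-en-1-yl]oxy}diphenylsilane | C=C(C)C[C@](C)(CCO[Si](c1ccccc1)(c1ccccc1)C(C)(C)C)OO | intermediate
15 | methyl acrylate | C=CC(=O)OC | starting material
16 | {[(3R,5S)-5-(2-{[tert-butyl(diphenyl)silyl]oxy}ethyl)-3,5-dimethyl-1,2-dioxolan-3-yl]methyl}mercury acetate (CH2HgOAc trans to the silyloxyethyl arm) | CC(=O)O[Hg]C[C@@]1(C)C[C@](C)(CCO[Si](c2ccccc2)(c2ccccc2)C(C)(C)C)OO1 | intermediate
17 | methyl 4-[(3S,5S)-5-(2-{[tert-butyl(diphenyl)silyl]oxy}ethyl)-3,5-dimethyl-1,2-dioxolan-3-yl]butanoate | COC(=O)CCC[C@@]1(C)C[C@](C)(CCO[Si](c2ccccc2)(c2ccccc2)C(C)(C)C)OO1 | intermediate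
18 | 4-[(3S,5S)-5-(2-{[tert-butyl(diphenyl)silyl]oxy}ethyl)-3,5-dimethyl-1,2-dioxolan-3-yl]butanal | O=CCCC[C@@]1(C)C[C@](C)(CCO[Si](c2ccccc2)(c2ccccc2)C(C)(C)C)OO1 | intermediate
19 | [2-(1,3-dioxolan-2-yl)ethyl]triphenylphosphonium bromide | [Br-].c1ccc(cc1)[P+](CCC1OCCO1)(c1ccccc1)c1ccccc1 | starting material
20 | tert-butyl(2-{(3S,5S)-5-[(4Z)-6-(1,3-dioxolan-2-yl)hex-4-en-1-yl]-3,5-dimethyl-1,2-dioxolan-3-yl}ethoxy)diphenylsilane | C1COC(C/C=C\CCC[C@@]2(C)C[C@](C)(CCO[Si](c3ccccc3)(c3ccccc3)C(C)(C)C)OO2)O1 | intermediate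
21 | tert-butyl(2-{(3S,5S)-5-[6-(1,3-dioxolan-2-yl)hexyl]-3,5-dimethyl-1,2-dioxolan-3-yl}ethoxy)diphenylsilane | C1COC(CCCCCC[C@@]2(C)C[C@](C)(CCO[Si](c3ccccc3)(c3ccccc3)C(C)(C)C)OO2)O1 | intermediate
22 | 7-[(3S,5S)-5-(2-{[tert-butyl(diphenyl)silyl]oxy}ethyl)-3,5-dimethyl-1,2-dioxolan-3-yl]heptanal | O=CCCCCCC[C@@]1(C)C[C@](C)(CCO[Si](c2ccccc2)(c2ccccc2)C(C)(C)C)OO1 | intermediate
23 | (triphenylphosphoranylidene)acetaldehyde | O=CC=P(c1ccccc1)(c1ccccc1)c1ccccc1 | starting material
24 | (2E)-9-[(3S,5S)-5-(2-{[tert-butyl(diphenyl)silyl]oxy}ethyl)-3,5-dimethyl-1,2-dioxolan-3-yl]non-2-enal | O=C/C=C/CCCCCC[C@@]1(C)C[C@](C)(CCO[Si](c2ccccc2)(c2ccccc2)C(C)(C)C)OO1 | intermediate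
25 | (3Z)-hex-3-en-1-ol | CC/C=C\CCO | starting material
26 | 5-{[(3Z)-hex-3-en-1-yl]sulfanyl}-1-phenyl-1H-tetrazole | CC/C=C\CCSc1nnnn1-c1ccccc1 | intermediate
27 | 5-{[(3Z)-hex-3-en-1-yl]sulfonyl}-1-phenyl-1H-tetrazole | CC/C=C\CCS(=O)(=O)c1nnnn1-c1ccccc1 | intermediate
28 | tert-butyl(2-{(3S,5S)-3,5-dimethyl-5-[(7E,9E,12Z)-pentadeca-7,9,12-trien-1-yl]-1,2-dioxolan-3-yl}ethoxy)diphenylsilane | CC/C=C\C/C=C/C=C/CCCCCC[C@@]1(C)C[C@](C)(CCO[Si](c2ccccc2)(c2ccccc2)C(C)(C)C)OO1 | intermediate
29 | 2-{(3S,5S)-3,5-dimethyl-5-[(7E,9E,12Z)-pentadeca-7,9,12-trien-1-yl]-1,2-dioxolan-3-yl}ethan-1-ol | CC/C=C\C/C=C/C=C/CCCCCC[C@@]1(C)C[C@](C)(CCO)OO1 | intermediate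
30 | {(3R,5S)-3,5-dimethyl-5-[(7E,9E,12Z)-pentadeca-7,9,12-trien-1-yl]-1,2-dioxolan-3-yl}acetaldehyde | CC/C=C\C/C=C/C=C/CCCCCC[C@@]1(C)C[C@](C)(CC=O)OO1 | intermediate
31 | {(3R,5S)-3,5-dimethyl-5-[(7E,9E,12Z)-pentadeca-7,9,12-trien-1-yl]-1,2-dioxolan-3-yl}acetic acid | CC/C=C\C/C=C/C=C/CCCCCC[C@@]1(C)C[C@](C)(CC(=O)O)OO1 | target

Total step count: 20. Longest linear sequence: 18 (steps 1–15 and 18–20). Steps 16 and 17 form the two-step sulfone branch.

Steps most likely to fail

Step 10.
- What may go wrong: the C1′ radical may collapse onto the neighbouring O–O bond before it meets acrylate. It may instead be quenched directly by the mercury hydride, or the adduct radical may telomerise with more acrylate. Facial control at C5 may also be weak.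
- Fallback: it uses known reaction types only, sets out from 13 and comes back at 21. It makes C5–C1′ by a polar reaction, so no β-peroxyalkyl radical arises.
  - Ozonolysis of 13 (O3, CH2Cl2, −78 °C; Me2S, which leaves dialkyl peroxides alone) should give the β-peroxy methyl ketone F1.
  - TsOH in MeOH removes the peroxyketal. The freed hydroperoxide then closes on the ketone and is ketalised to the 5-methoxy-1,2-dioxolane F2 (both C5 epimers).
  - SnCl4 and allyltrimethylsilane in CH2Cl2 at −78 °C ionise F2 to the peroxycarbenium ion. This is allylated on the face away from the silyloxyethyl arm to give the 5-allyl-1,2-dioxolane F3.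
  - Cross metathesis follows with 2-(pent-4-en-1-yl)-1,3-dioxolane F4, which is made from commercial hex-5-enal and ethane-1,2-diol with TsOH. Second-generation Grubbs catalyst, RuCl2(=CHPh)(PCy3)(H2IMes), should give the C2′=C3′ alkene F5.
  - Diimide under the conditions of step 13 delivers 21.

Step 7.
- What may go wrong: the opening may drift toward a free tertiary cation. That would erode the inversion at C3 and expose the methallyl alkene to acid.
- Fallback: enantiopurity is taken from a resolution instead of from the substitution. It sets out from 12, isolated after the first stage of step 8, and comes back at 12 as a single enantiomer.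
  - The opening is run for throughput and alkene safety alone, for example near neutrality with MoO2(acac)2 as catalyst.
  - Scalemic 12 is acylated with commercial (1S,4R)-camphanic chloride (pyridine, DMAP, CH2Cl2).
  - The (3R) camphanate ester F6 is separated from its diastereomer by crystallisation or chromatography.
  - K2CO3 in MeOH, to which the peroxyketal is inert, returns 12 for the silylation stage of step 8.

Step 18.
- What may go wrong: E/Z control at C9′=C10′ may be poor. The metalated homoallylic sulfone may lose sulfinate by β-elimination, and the enal may be deprotonated at its γ-position.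
- Fallback: the diene is closed one bond earlier, at C7′=C8′, by a Horner–Wadsworth–Emmons reaction. It sets out from 25 and from aldehyde 22 (steps 15–17 are dropped) and comes back at 28.
  - Dess–Martin oxidation of 25 gives (3Z)-hex-3-enal F7.
  - F7 is treated at once with Ph3P=CHCO2Et to give ethyl (2E,5Z)-octa-2,5-dienoate F8.
  - iBu2AlH gives (2E,5Z)-octa-2,5-dien-1-ol F9.
  - An Appel reaction (CBr4, PPh3) gives (2E,5Z)-1-bromoocta-2,5-diene F10.
  - A Michaelis–Arbuzov reaction with P(OEt)3 gives diethyl [(2E,5Z)-octa-2,5-dien-1-yl]phosphonate F11.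
  - Deprotonation with LiN(SiMe3)2 in THF at −78 °C and addition of 22 should give 28, since allylic phosphonate anions favour the E alkene with unbranched aldehydes.

Further compounds
F1 | step 10 | (4S)-6-{[tert-butyl(diphenyl)silyl]oxy}-4-[(2-methoxypropan-2-yl)peroxy]-4-methylhexan-2-one | CC(=O)C[C@](C)(CCO[Si](c1ccccc1)(c1ccccc1)C(C)(C)C)OOC(C)(C)OC
F2 | step 10 | tert-butyl{2-[(3S)-5-methoxy-3,5-dimethyl-1,2-dioxolan-3-yl]ethoxy}diphenylsilane (both C5 epimers) | COC1(C)C[C@](C)(CCO[Si](c2ccccc2)(c2ccccc2)C(C)(C)C)OO1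
F3 | step 10 | tert-butyl{2-[(3S,5S)-3,5-dimethyl-5-(prop-2-en-1-yl)-1,2-dioxolan-3-yl]ethoxy}diphenylsilane | C=CC[C@@]1(C)C[C@](C)(CCO[Si](c2ccccc2)(c2ccccc2)C(C)(C)C)OO1
F4 | step 10 | 2-(pent-4-en-1-yl)-1,3-dioxolane | C=CCCCC1OCCO1
F5 | step 10 | tert-butyl(2-{(3S,5S)-5-[(2E)-6-(1,3-dioxolan-2-yl)hex-2-en-1-yl]-3,5-dimethyl-1,2-dioxolan-3-yl}ethoxy)diphenylsilane | C1COC(CCC/C=C/C[C@@]2(C)C[C@](C)(CCO[Si](c3ccccc3)(c3ccccc3)C(C)(C)C)OO2)O1
F6 | step 7 | (3R)-3-[(2-methoxypropan-2-yl)peroxy]-3,5-dimethylhex-5-en-1-yl (1S,4R)-4,7,7-trimethyl-3-oxo-2-oxabicyclo[2.2.1]heptane-1-carboxylate | C[C@]12CC[C@](C(=O)OCC[C@@](C)(CC(C)=C)OOC(C)(C)OC)(OC1=O)C2(C)C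
F7 | step 18 | (3Z)-hex-3-enal | CC/C=C\CC=O
F8 | step 18 | ethyl (2E,5Z)-octa-2,5-dienoate | CC/C=C\C/C=C/C(=O)OCC
F9 | step 18 | (2E,5Z)-octa-2,5-dien-1-ol | CC/C=C\C/C=C/CO
F10 | step 18 | (2E,5Z)-1-bromoocta-2,5-diene | CC/C=C\C/C=C/CBr
F11 | step 18 | diethyl [(2E,5Z)-octa-2,5-dien-1-yl]phosphonate | CC/C=C\C/C=C/CP(=O)(OCC)OCC
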